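## Structural features

The target is an achiral flavone: a benzo-fused 4-pyranone (ring A fused to ring C) that carries ring B on C2 through the C2–C1' bond. There is no stereocentre, so no question of neighbouring stereocentres arises. Ring A has the phloroglucinol pattern (O1, 5-OH, 7-OMe), and its 5-hydroxyl is hydrogen-bonded to the C4 carbonyl, which makes it the least reactive phenol. Ring B is pentasubstituted, with four contiguous oxygens (2'-OH, 3'-OMe, 4'-OMe, 5'-OH) and one hydrogen at C6'; because the two hydroxyls are para, it is a 2,3-dimethoxyhydroquinone, the reduced form of a 2,3-dimethoxy-1,4-benzoquinone. Fragile points are this electron-rich hydroquinone (air oxidation), the pyranone (opened by hard nucleophiles and strong base, with the 2'-hydroxyl able to re-close it the wrong way round), and the three-to-three split of free phenols and methyl ethers, which forbids any late unselective methylation or demethylation. The real difficulty is therefore ring B: its regiodefined, differentiated oxygenation and its attachment to C2 without a long traffic of protecting groups. The key step exploits two features. First, C2', C3', C4' and C5' carry oxygen in the order carbonyl-derived, methoxy, methoxy, carbonyl-derived, which are exactly the four carbons of a squaric acid diester, so only C1' and C6' must come from a two-carbon unit. Second, "hydroquinone ring B plus C2=C3" is an isomer of "quinone ring B plus C2H–C3H2", so a quinone-forming ring expansion on a chromanone reaches the target by hydrogen shifts alone. In one sentence: ring B is created last, by thermal ring expansion of a 4-alkynyl-4-hydroxycyclobutenone (a squarate–acetylene adduct hung on C2 of a chromanone) that is an isomer of the target.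

## Logic of the disconnections

14 to 13. No skeletal bond is cut; two hydrogens are moved back, from O2' and O5' of ring B to C2 and C3 of ring C. The reason is that a quinone is what a squarate ring expansion delivers, and an sp3 C2 is what carbon–carbon bond formation at C2 of a chromone delivers. The gain is that no separate oxidation or reduction is needed. The demand on the forward step is a mild base that moves these hydrogens without opening the pyranone or adding to the quinone.

13 to 10. The C1'–C2' bond of ring B is cut and the four-membered ring is re-formed between C2' and C5'. C2' to C5' then come from a cyclobutenone, and C6' and C1' from an alkyne. The gain is large: a pentasubstituted arene with differentiated oxygens is replaced by a squarate-derived ring that already carries both methoxy groups and both future hydroxyl oxygens in the right places. The forward step must close the six-membered and not the five-membered ring. That requires an sp3 carbon at the alkyne terminus, which is why C2 is carried as the chromanone and not the chromone. It also requires a free tertiary hydroxyl as hydrogen donor.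

10 to 4 and 6. The bond between C2 of ring C and the alkyne carbon is cut. C2 is the one carbon of a chromone that becomes strongly electrophilic on O-silylation (benzopyrylium ion), and a terminal alkyne is a nucleophile under copper catalysis. Joining in this order avoids an acetylide next to an enolisable ketone. The forward step needs attack at C2 only, transient silylation of the two hydroxyls, and a cyclobutenone that tolerates the silyl triflate.

4 to 1 and 2. The bond between the carbinol carbon and the alkyne is cut, which is a 1,2-addition of an acetylide to one carbonyl of the squarate ester. The forward step needs mono-addition and a neutral, cold work-up so that the adduct does not lose methanol.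

6 to 5. The O7–CH3 bond is cut. The forward step needs methylation of the free 7-hydroxyl only, which the hydrogen bond of the 5-hydroxyl secures.

## Other disconnections considered

Alternative 1: The first plan to come to mind cuts O1–C2 and C2–C3 (Baker–Venkataraman). The acid A1 (2,5-bis(benzyloxy)-3,4-dimethoxybenzoic acid) would be esterified onto the acetophenone A2 (1-[2-(benzyloxy)-6-hydroxy-4-methoxyphenyl]ethanone). Base-induced acyl transfer would give the 1,3-diketone A3, acid would close it to the tribenzyl flavone A4, and hydrogenolysis would give 14. The chosen plan is preferred on step economy and because this route buys the hard part instead of solving it. A1 is not a stock compound and would need its own sequence of oxygenation, protection and carboxylation. Three benzyl groups are put on and taken off, and the count would be about twice that of the chosen route.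

Alternative 2: A three-component assembly cuts C4a–C4, C4–C3 and O1–C2. The iodophenol A5 (3-(benzyloxy)-2-iodo-5-methoxyphenol), carbon monoxide and the arylacetylene A6 (1,4-bis(benzyloxy)-5-ethynyl-2,3-dimethoxybenzene) would be joined by a carbonylative Sonogashira coupling (PdCl2(PPh3)2, CuI, amine) to the ynone A7, which would close 6-endo to A4. The components meet at the core, but ring B is again untouched: A6 needs all the oxygenation work of A1 plus a homologation. A5 needs a regioselective iodination between two oxygens, and the closure of A7 can also go 5-exo to an aurone. The chosen plan builds ring B instead of carrying it.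

Alternative 3: The C2–C1' bond is cut. Chromone 6 and 2,3-dimethoxy-1,4-benzoquinone A8 would be joined by a dehydrogenative coupling (Pd(OAc)2, oxidant) to the quinonyl chromone A9, and reduction would give 14. This is the shortest plan on paper, but electrophilic divalent palladium attacks a chromone at C3, the nucleophilic β-carbon of its enol ether system. Insertion of the quinone would then give the C3-linked isomer A10 with isoflavone connectivity. In the chosen plan the new bond at C2 is made by a nucleophile on a benzopyrylium ion, where C2 is the only open electrophilic site.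

Key step: step 4

Assumption: 1, 2 (as its THF solution) and 5 are taken as purchasable. Chiral intermediates are racemic (diastereomer mixtures where two centres are present), which is immaterial because all centres are erased in step 4.

## Route

Step 1
Reactants: 1 dimethyl squarate (3,4-dimethoxycyclobut-3-ene-1,2-dione); 2 ethynylmagnesium bromide
Product: 4 4-ethynyl-4-hydroxy-2,3-dimethoxycyclobut-2-en-1-one (racemic), via bromomagnesium alkoxide 3 (not isolated)
Conditions: 2 (1.05 equiv, 0.5 M in THF), THF, −78 → −40 °C; sat. aq. NH4Cl, −78 → 0 °C
Reagents that add atoms: none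
Why: 1,2-addition of an acetylide to one carbonyl of a squarate ester, the standard entry to 4-alkynyl-4-hydroxycyclobutenones; the alkoxide 3 deactivates the second carbonyl, and the cold, near-neutral quench avoids acid-induced loss of methanol. The new carbinol centre is formed racemic and is destroyed in step 4.

Step 2
Reactants: 5 5,7-dihydroxy-4H-chromen-4-one
Product: 6 5-hydroxy-7-methoxy-4H-chromen-4-one
Conditions: MeI (1.1 equiv), K2CO3 (1.1 equiv), acetone, 50 °C
Reagents that add atoms: iodomethane, CI
Why: Williamson ether synthesis; the 7-hydroxyl is the acidic, free vinylogous acid, whereas the 5-hydroxyl is held in a hydrogen bond to C4=O and should stay unalkylated with one equivalent of base and electrophile.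

Step 3
Reactants: 4 4-ethynyl-4-hydroxy-2,3-dimethoxycyclobut-2-en-1-one; 6 5-hydroxy-7-methoxy-4H-chromen-4-one
Product: 10 4-hydroxy-4-[(5-hydroxy-7-methoxy-4-oxo-3,4-dihydro-2H-chromen-2-yl)ethynyl]-2,3-dimethoxycyclobut-2-en-1-one (mixture of racemic diastereomers), via benzopyrylium triflate 7 (not isolated), via silylated alkynol 8 (not isolated), via trisilylated adduct 9 (not isolated)
Conditions: 6, TMSOTf (2.2 equiv), iPr2NEt (1.2 equiv), CH2Cl2, 0 °C; 4, TMSOTf (1.1 equiv), iPr2NEt (1.3 equiv), CH2Cl2, −78 °C; combine, CuI (10 mol %), iPr2NEt (1.5 equiv), −40 → 0 °C; then 10% aq. citric acid, THF, 0 → 23 °C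
Reagents that add atoms: none
Why: Copper-catalysed conjugate alkynylation of a chromone through its 4-silyloxybenzopyrylium ion: silylation of the carbonyl oxygen (and, transiently, of both hydroxyls) gives 7, and the monovalent copper acetylide of 8 attacks C2, the only open electrophilic carbon since C4 carries the siloxy group. Mild acid then hydrolyses the silyl enol ether and both silyl ethers of 9, returning the ketone, the 5-hydroxyl and the tertiary hydroxyl needed in step 4. The new centre at C2 is formed without control, which does not matter.

Step 4
Reactants: 10 4-hydroxy-4-[(5-hydroxy-7-methoxy-4-oxo-3,4-dihydro-2H-chromen-2-yl)ethynyl]-2,3-dimethoxycyclobut-2-en-1-one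
Product: 14 2-(2,5-dihydroxy-3,4-dimethoxyphenyl)-5-hydroxy-7-methoxy-4H-chromen-4-one (the target), via enynylketene 11 (not isolated), via ring-B diradical 12 (not isolated), via quinonyl chromanone 13 (not isolated)
Conditions: p-xylene (degassed, 0.01 M), 138 °C, Ar; then 23 °C, Et3N (0.2 equiv); work-up under Ar
Reagents that add atoms: none
Why: Heating opens the cyclobutenone by conrotatory 4π electrocyclic cleavage of the bond between the carbonyl and carbinol carbons; the hydroxyl rotates outward, so the alkynyl arm of ketene 11 lies next to the ketene carbon. That carbon then bonds to the far alkyne carbon (the one bearing C2 of the chromanone), a six-membered closure of the Moore type that forms the C1'–C2' bond and ring B as the σ,π-diradical 12, and transfer of the hydroxyl hydrogen from O5' to the aryl radical at C6' gives quinone 13. This is the known thermal rearrangement of 4-alkynyl-4-hydroxycyclobutenones to 1,4-benzoquinones, the closest precedent being its use for 2,3-dimethoxyquinones. The selectivity needed is six- over five-membered closure (the latter would lead to an alkylidenecyclopentenedione); five-membered closure is favoured only when the alkyne terminus carries a group that stabilises the exocyclic vinyl radical, and here the terminus is the sp3 carbon C2, which is why the chromanone and not the chromone enters this step. Quinone 13 is a redox isomer of 14: Et3N removes the C2–H, a vinylogous α-hydrogen of the quinone, to give an ortho-quinone methide. Loss of a C3–H next to C4=O (a 1,5-hydrogen shift or a second deprotonation) then aromatises ring B to the hydroquinone and sets C2=C3, the known tautomerisation of alkylquinones to alkenylhydroquinones. The driving force is aromatisation of ring B together with formation of the chelated, fully conjugated 4-pyranone. No stereocentre is created, the two centres of 10 are erased, and the whole step is an isomerisation (10 and 14 are both C18H16O8) that needs no oxidant, reductant or protecting group.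

## Compound list

1 | dimethyl squarate (3,4-dimethoxycyclobut-3-ene-1,2-dione) | COC1=C(OC)C(=O)C1=O | starting material
2 | ethynylmagnesium bromide | C#C[Mg]Br | starting material
3 | bromomagnesium 1-ethynyl-2,3-dimethoxy-4-oxocyclobut-2-en-1-olate (racemic, not isolated) | COC1=C(OC)C(O[Mg]Br)(C#C)C1=O | intermediate
4 | 4-ethynyl-4-hydroxy-2,3-dimethoxycyclobut-2-en-1-one (racemic) | COC1=C(OC)C(O)(C#C)C1=O | intermediate
5 | 5,7-dihydroxy-4H-chromen-4-one | O=c1ccoc2cc(O)cc(O)c12 | starting material
6 | 5-hydroxy-7-methoxy-4H-chromen-4-one | COc1cc(O)c2c(=O)ccoc2c1 | intermediate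
7 | 7-methoxy-4,5-bis(trimethylsilyloxy)chromenylium trifluoromethanesulfonate (not isolated) | COc1cc(O[Si](C)(C)C)c2c(O[Si](C)(C)C)cc[o+]c2c1.[O-]S(=O)(=O)C(F)(F)F | intermediate
8 | 4-ethynyl-2,3-dimethoxy-4-(trimethylsilyloxy)cyclobut-2-en-1-one (racemic, not isolated) | COC1=C(OC)C(O[Si](C)(C)C)(C#C)C1=O | intermediate
9 | 2,3-dimethoxy-4-{[7-methoxy-4,5-bis(trimethylsilyloxy)-2H-chromen-2-yl]ethynyl}-4-(trimethylsilyloxy)cyclobut-2-en-1-one (diastereomer mixture, not isolated) | COC1=C(OC)C(O[Si](C)(C)C)(C#CC2C=C(O[Si](C)(C)C)c3c(O[Si](C)(C)C)cc(OC)cc3O2)C1=O | intermediate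
10 | 4-hydroxy-4-[(5-hydroxy-7-methoxy-4-oxo-3,4-dihydro-2H-chromen-2-yl)ethynyl]-2,3-dimethoxycyclobut-2-en-1-one (mixture of racemic diastereomers) | COC1=C(OC)C(O)(C#CC2CC(=O)c3c(O)cc(OC)cc3O2)C1=O | intermediate
11 | (3Z)-4-hydroxy-6-(5-hydroxy-7-methoxy-4-oxo-3,4-dihydro-2H-chromen-2-yl)-2,3-dimethoxyhexa-1,3-dien-5-yn-1-one (ketene, not isolated) | O=C=C(OC)/C(OC)=C(/O)C#CC1CC(=O)c2c(O)cc(OC)cc2O1 | intermediate
12 | ring-B diradical of 2-aryl-5-hydroxy-7-methoxychroman-4-one: oxygen radical on C2', carbon radical at C6', 3',4'-dimethoxy, 5'-hydroxy (not isolated) | COc1c(OC)c([O])c(C2CC(=O)c3c(O)cc(OC)cc3O2)[c]c1O | intermediate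
13 | 2-(4,5-dimethoxy-3,6-dioxocyclohexa-1,4-dien-1-yl)-5-hydroxy-7-methoxy-2,3-dihydro-4H-chromen-4-one (racemic, not isolated) | COC1=C(OC)C(=O)C(C2CC(=O)c3c(O)cc(OC)cc3O2)=CC1=O | intermediate
14 | 2-(2,5-dihydroxy-3,4-dimethoxyphenyl)-5-hydroxy-7-methoxy-4H-chromen-4-one (CNP0170944.0; no stereocentre) | COc1cc(O)c2c(=O)cc(-c3cc(O)c(OC)c(OC)c3O)oc2c1 | target

## Step count and risks

Total step count: 4. Longest linear sequence: 3 steps (1, 3, 4 or 2, 3, 4).

Least certain steps:

Step 4 (key step). The most likely failure is closure of ketene 11 to a five-membered instead of a six-membered ring, or hydrogen transfer within diradical 12 from a carbon of the chromanone instead of from the hydroxyl. Both arise because the diradical pathway leaves a choice of ring size and of hydrogen donor. A second risk is base-induced opening of the chromanone (β-elimination of the aryl oxygen) during the amine treatment, which would expose a reactive vinylquinone before the hydrogen shifts are complete.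

The fallback replaces the diradical closure by a pericyclic one. It sets out from 10: semi-hydrogenation (H2, Pd/CaCO3 poisoned with Pb(OAc)2, quinoline, EtOAc) should give 4-hydroxy-4-[(Z)-2-(5-hydroxy-7-methoxy-4-oxo-3,4-dihydro-2H-chromen-2-yl)ethenyl]-2,3-dimethoxycyclobut-2-en-1-one F1. Heating F1 in toluene at 110 °C should open the ring to a dienylketene that closes by 6π electrocyclisation, with no choice of ring size, and tautomerises to the hydroquinone flavanone 2-(2,5-dihydroxy-3,4-dimethoxyphenyl)-5-hydroxy-7-methoxy-2,3-dihydro-4H-chromen-4-one F2. Oxidation of F2 with Ag2O in Et2O should give quinone 13, where the route is rejoined for the amine-mediated tautomerisation to 14.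

Step 3. The most likely failure is ionisation of the silylated tertiary carbinol of 8 under the silyl triflate, followed by 1,3-transposition of oxygen and loss of the cyclobutenone. The other risk is sluggish capture of benzopyrylium ion 7, which three oxygen donors stabilise.

The fallback inverts the order of the two carbon–carbon bond formations, so that the cyclobutenone never meets a silyl triflate. It sets out from 6: TBSOTf (2.2 equiv), iPr2NEt, CuI and ethynyltrimethylsilane in CH2Cl2, with non-aqueous work-up, should give 4,5-bis(tert-butyldimethylsilyloxy)-7-methoxy-2-[(trimethylsilyl)ethynyl]-2H-chromene F3, in which the ketone stays masked as its silyl enol ether. K2CO3 in MeOH at 0 °C should remove the alkynyl silyl group to give 4,5-bis(tert-butyldimethylsilyloxy)-2-ethynyl-7-methoxy-2H-chromene F4. Deprotonation with n-BuLi in THF at −78 °C and addition to 1 should give 4-{[4,5-bis(tert-butyldimethylsilyloxy)-7-methoxy-2H-chromen-2-yl]ethynyl}-4-hydroxy-2,3-dimethoxycyclobut-2-en-1-one F5. HF·pyridine in THF at 0 °C should then free the ketone and the phenol and return the route at 10.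

Step 1. The most likely failures are addition–elimination at an enol ether carbon with loss of methoxide, a second addition caused by the bis-metalated acetylene present in the Grignard solution, and loss of methanol from the adduct on work-up. All follow from the high electrophilicity of every carbon of the squarate.

The fallback uses a capped acetylene that can add only once. It sets out from 1: lithium (trimethylsilyl)acetylide (from ethynyltrimethylsilane and n-BuLi, THF, −78 °C) should give 4-hydroxy-2,3-dimethoxy-4-[(trimethylsilyl)ethynyl]cyclobut-2-en-1-one F6. Buffered fluoride (KF, AcOH, MeOH, 0 °C) should remove the silyl cap and return the route at 4.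

## Further compounds

F1 | step 4 | 4-hydroxy-4-[(Z)-2-(5-hydroxy-7-methoxy-4-oxo-3,4-dihydro-2H-chromen-2-yl)ethenyl]-2,3-dimethoxycyclobut-2-en-1-one (diastereomer mixture) | COC1=C(OC)C(O)(/C=C\C2CC(=O)c3c(O)cc(OC)cc3O2)C1=O
F2 | step 4 | 2-(2,5-dihydroxy-3,4-dimethoxyphenyl)-5-hydroxy-7-methoxy-2,3-dihydro-4H-chromen-4-one (racemic) | COc1cc(O)c2C(=O)CC(c3cc(O)c(OC)c(OC)c3O)Oc2c1
F3 | step 3 | 4,5-bis(tert-butyldimethylsilyloxy)-7-methoxy-2-[(trimethylsilyl)ethynyl]-2H-chromene (racemic) | COc1cc(O[Si](C)(C)C(C)(C)C)c2C(O[Si](C)(C)C(C)(C)C)=CC(C#C[Si](C)(C)C)Oc2c1
F4 | step 3 | 4,5-bis(tert-butyldimethylsilyloxy)-2-ethynyl-7-methoxy-2H-chromene (racemic) | COc1cc(O[Si](C)(C)C(C)(C)C)c2C(O[Si](C)(C)C(C)(C)C)=CC(C#C)Oc2c1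
F5 | step 3 | 4-{[4,5-bis(tert-butyldimethylsilyloxy)-7-methoxy-2H-chromen-2-yl]ethynyl}-4-hydroxy-2,3-dimethoxycyclobut-2-en-1-one (diastereomer mixture) | COC1=C(OC)C(O)(C#CC2C=C(O[Si](C)(C)C(C)(C)C)c3c(O[Si](C)(C)C(C)(C)C)cc(OC)cc3O2)C1=O
F6 | step 1 | 4-hydroxy-2,3-dimethoxy-4-[(trimethylsilyl)ethynyl]cyclobut-2-en-1-one (racemic) | COC1=C(OC)C(O)(C#C[Si](C)(C)C)C1=O
A1 | alternative 1 | 2,5-bis(benzyloxy)-3,4-dimethoxybenzoic acid | COc1c(OC)c(OCc2ccccc2)c(C(=O)O)cc1OCc1ccccc1
A2 | alternative 1 | 1-[2-(benzyloxy)-6-hydroxy-4-methoxyphenyl]ethan-1-one | CC(=O)c1c(O)cc(OC)cc1OCc1ccccc1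
A3 | alternative 1 | 1-[2-(benzyloxy)-6-hydroxy-4-methoxyphenyl]-3-[2,5-bis(benzyloxy)-3,4-dimethoxyphenyl]propane-1,3-dione | COc1cc(O)c(C(=O)CC(=O)c2cc(OCc3ccccc3)c(OC)c(OC)c2OCc2ccccc2)c(OCc2ccccc2)c1
A4 | alternative 1 | 5-(benzyloxy)-2-[2,5-bis(benzyloxy)-3,4-dimethoxyphenyl]-7-methoxy-4H-chromen-4-one | COc1cc(OCc2ccccc2)c2c(=O)cc(-c3cc(OCc4ccccc4)c(OC)c(OC)c3OCc3ccccc3)oc2c1
A5 | alternative 2 | 3-(benzyloxy)-2-iodo-5-methoxyphenol | COc1cc(O)c(I)c(OCc2ccccc2)c1
A6 | alternative 2 | 1,4-bis(benzyloxy)-5-ethynyl-2,3-dimethoxybenzene | COc1c(OC)c(OCc2ccccc2)c(C#C)cc1OCc1ccccc1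
A7 | alternative 2 | 1-[2-(benzyloxy)-6-hydroxy-4-methoxyphenyl]-3-[2,5-bis(benzyloxy)-3,4-dimethoxyphenyl]prop-2-yn-1-one | COc1cc(O)c(C(=O)C#Cc2cc(OCc3ccccc3)c(OC)c(OC)c2OCc2ccccc2)c(OCc2ccccc2)c1
A8 | alternative 3 | 2,3-dimethoxycyclohexa-2,5-diene-1,4-dione | COC1=C(OC)C(=O)C=CC1=O
A9 | alternative 3 | 2-(4,5-dimethoxy-3,6-dioxocyclohexa-1,4-dien-1-yl)-5-hydroxy-7-methoxy-4H-chromen-4-one | COC1=C(OC)C(=O)C(c2cc(=O)c3c(O)cc(OC)cc3o2)=CC1=O
A10 | alternative 3 | 3-(4,5-dimethoxy-3,6-dioxocyclohexa-1,4-dien-1-yl)-5-hydroxy-7-methoxy-4H-chromen-4-one | COC1=C(OC)C(=O)C(c2coc3cc(OC)cc(O)c3c2=O)=CC1=O
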